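**Retrosynthetic overview**
- The target is the (E)-p-coumarate of junenol (5α-eudesm-4(15)-en-6α-ol); the ester is cut to junenol and commercial (E)-4-acetoxycinnamic acid.
- Junenol: exocyclic methylene from a C4 ketone (Wittig); C4 oxygen and 5α-H from hydroboration of a 4-ene; 6α-oxygen from α-epoxidation of a 5-ene followed by amide-base isomerisation to the 4-en-6α-ol.
- The 5-ene (15-nor-eudesm-5-ene) comes from the Robinson enone by deconjugative reduction and Barton–McCombie deoxygenation.
- Key C–C bond (C10–C1, quaternary centre): intermolecular asymmetric Michael addition of the (R)-1-phenylethylamine imine of (+)-dihydrocarvone to methyl vinyl ketone; an aldol condensation then closes the ring.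
- Ring order: ring B is taken from dihydrocarvone (C7 from the chiral pool); ring A is formed second by the Michael/aldol annulation.

Assumption: eudesmane numbering is used for the decalin (C10 = methyl-bearing ring-fusion carbon, C5 = other ring-fusion carbon, C4 = methylene carbon, C6 = carbinol carbon, C7 = isopropyl carbon; "15-nor" = no carbon on C4); β is the face of the C10 methyl, α the opposite face. Commercial (+)-dihydrocarvone is the usual mixture of C2 epimers, which converge in step 1.

**Route**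

Step 1
Reactants: 1 (+)-dihydrocarvone [(2R,5R)-2-methyl-5-(prop-1-en-2-yl)cyclohexan-1-one]; 2 (R)-1-phenylethylamine; 3 methyl vinyl ketone (but-3-en-2-one)
Product: 6 (2S,5R)-2-methyl-2-(3-oxobutyl)-5-(prop-1-en-2-yl)cyclohexan-1-one, via imine 4 (not isolated), via Michael-adduct imine 5 (not isolated)
Conditions: (i) 2, TsOH·H2O (cat.), toluene, reflux, Dean–Stark; (ii) 3, hydroquinone (trace), THF, 40 °C, 3 d; (iii) 10% aq. AcOH, rt
Reagents that add atoms: methyl vinyl ketone (3), C=CC(C)=O
Why: Asymmetric Michael addition of a chiral imine (d'Angelo): the more substituted secondary-enamine tautomer of 4 adds to the enone through a compact aza-ene-like transition state on the face away from the phenyl group of the auxiliary, creating the quaternary carbon (future C10) as 2S with methyl cis to isopropenyl, while C5 (future C7) comes unchanged from the chiral pool.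

Step 2
Reactants: 6 (2S,5R)-2-methyl-2-(3-oxobutyl)-5-(prop-1-en-2-yl)cyclohexan-1-one
Product: 7 (4aS,7R)-4a-methyl-7-(prop-1-en-2-yl)-4,4a,5,6,7,8-hexahydronaphthalen-2(3H)-one (15-nor-eudesma-4,11-dien-3-one)
Conditions: NaOMe (0.3 equiv), MeOH, 60 °C
Reagents that add atoms: none
Why: Intramolecular aldol condensation (second half of the Robinson annulation) of the methyl ketone onto the ring carbonyl closes ring A as the conjugated enone without touching a stereocentre.

Step 3
Reactants: 7 (4aS,7R)-4a-methyl-7-(prop-1-en-2-yl)-4,4a,5,6,7,8-hexahydronaphthalen-2(3H)-one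
Product: 8 (4aS,7R)-4a-methyl-7-(propan-2-yl)-4,4a,5,6,7,8-hexahydronaphthalen-2(3H)-one (15-nor-eudesm-4-en-3-one)
Conditions: H2 (1 atm), RhCl(PPh3)3 (5 mol %), toluene, rt
Reagents that add atoms: none
Why: Homogeneous hydrogenation with RhCl(PPh3)3 saturates the unhindered 1,1-disubstituted alkene far faster than the trisubstituted conjugated one, so the enone and C7 are untouched.

Step 4
Reactants: 8 15-nor-eudesm-4-en-3-one
Product: 9 3-acetoxy-15-nor-eudesma-3,5-diene (dienol acetate; 7β-isopropyl and 10β-methyl)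
Conditions: isopropenyl acetate (neat), TsOH·H2O (cat.), reflux with slow distillation
Reagents that add atoms: isopropenyl acetate, CC(=C)OC(C)=O
Why: Acid-catalysed enol acetylation gives the thermodynamic heteroannular dienol acetate, which moves the unsaturation to C5=C6.

Step 5
Reactants: 9 3-acetoxy-15-nor-eudesma-3,5-diene
Product: 11 15-nor-eudesm-5-en-3β-ol, via deconjugated ketone 10 (not isolated)
Conditions: NaBH4 (4 equiv), EtOH/THF/H2O, 0 °C → rt
Reagents that add atoms: none
Why: Deconjugative reduction of a dienol acetate: borohydride cleaves the enol ester, the dienolate is protonated kinetically at C4 to the β,γ-unsaturated ketone 10, and this is reduced faster than it re-conjugates, axial hydride delivery giving mainly the equatorial 3β-alcohol (a centre removed in step 7).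

Step 6
Reactants: 11 15-nor-eudesm-5-en-3β-ol
Product: 12 O-(15-nor-eudesm-5-en-3β-yl) S-methyl dithiocarbonate
Conditions: NaH, imidazole (cat.), THF, rt; CS2; then MeI
Reagents that add atoms: carbon disulfide, S=C=S; iodomethane, CI
Why: Xanthate formation (alkoxide, CS2, MeI) prepares the secondary alcohol for radical deoxygenation.

Step 7
Reactants: 12 O-(15-nor-eudesm-5-en-3β-yl) S-methyl dithiocarbonate
Product: 13 15-nor-eudesm-5-ene [(4aR,7S)-4a-methyl-7-(propan-2-yl)-1,2,3,4,4a,5,6,7-octahydronaphthalene]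
Conditions: Bu3SnH, AIBN (cat.), toluene, 110 °C
Reagents that add atoms: none
Why: Barton–McCombie deoxygenation: the stannyl radical fragments the xanthate and the secondary C3 radical is reduced by Bu3SnH, leaving the C5=C6 alkene in place.

Step 8
Reactants: 13 15-nor-eudesm-5-ene
Product: 14 5α,6α-epoxy-15-nor-eudesmane
Conditions: mCPBA, CH2Cl2, 0 °C
Reagents that add atoms: meta-chloroperoxybenzoic acid, OOC(=O)c1cccc(Cl)c1
Why: Prilezhaev epoxidation occurs on the α face because the β face of the alkene is covered by the axial C10 methyl (and flanked by the 7β-isopropyl group), which fixes the C6–O bond as α (the minor β-epoxide is removed by chromatography).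

Step 9
Reactants: 14 5α,6α-epoxy-15-nor-eudesmane
Product: 15 15-nor-eudesm-4-en-6α-ol
Conditions: Et2Al–TMP (4 equiv; from 2,2,6,6-tetramethylpiperidine, n-BuLi, Et2AlCl), toluene, 0 °C → rt; then aqueous work-up
Reagents that add atoms: none
Why: Base-promoted epoxide-to-allylic-alcohol isomerisation (syn β-elimination through a cyclic aluminium amide transition state): the only β-hydrogens on the fully substituted epoxide carbon are those of C4, so the tertiary C5–O bond breaks and the 6α-oxygen keeps its configuration.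

Step 10
Reactants: 15 15-nor-eudesm-4-en-6α-ol
Product: 16 6α-(tert-butyldimethylsilyloxy)-15-nor-eudesm-4-ene
Conditions: TBSOTf, 2,6-lutidine, CH2Cl2, −78 → 0 °C
Reagents that add atoms: tert-butyldimethylsilyl triflate, CC(C)(C)[Si](C)(C)OS(=O)(=O)C(F)(F)F
Why: Silylation with the reactive silyl triflate protects the hindered allylic alcohol as a TBS ether that is stable to borane, oxidant and ylide.

Step 11
Reactants: 16 6α-(tert-butyldimethylsilyloxy)-15-nor-eudesm-4-ene
Product: 18 6α-(tert-butyldimethylsilyloxy)-15-nor-5α-eudesman-4α-ol, via alkylborane 17 (not isolated)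
Conditions: BH3·THF (3 equiv), THF, 0 °C → rt; then NaOH, H2O2, 0 °C → rt
Reagents that add atoms: hydrogen peroxide, OO
Why: Hydroboration–oxidation: boron adds to the less substituted C4 and hydrogen to C5 in a syn fashion from the α face opposite the axial C10 methyl, which sets the trans ring fusion (5α-H), and oxidation with retention gives the 4α-alcohol (C4 is made planar later).

Step 12
Reactants: 18 6α-(tert-butyldimethylsilyloxy)-15-nor-5α-eudesman-4α-ol
Product: 19 6α-(tert-butyldimethylsilyloxy)-15-nor-5α-eudesman-4-one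
Conditions: Dess–Martin periodinane, CH2Cl2, rt
Reagents that add atoms: none
Why: Dess–Martin oxidation of the secondary alcohol gives the ketone under near-neutral conditions that leave the silyl ether and the C5 centre (trans fusion, set in step 11) untouched.

Step 13
Reactants: 19 6α-(tert-butyldimethylsilyloxy)-15-nor-5α-eudesman-4-one
Product: 20 6α-(tert-butyldimethylsilyloxy)-5α-eudesm-4(15)-ene (junenol TBS ether)
Conditions: Ph3PCH3Br, KOtBu (slightly less than the salt), THF, 0 → 50 °C
Reagents that add atoms: methyltriphenylphosphonium bromide, C[P+](c1ccccc1)(c1ccccc1)c1ccccc1.[Br-]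
Why: Wittig methylenation with the non-stabilised ylide converts the C4 ketone into the exocyclic alkene; the β-silyloxy group is a poor leaving group and no free alkoxide base is present, so C5 and C6 are retained.

Step 14
Reactants: 20 6α-(tert-butyldimethylsilyloxy)-5α-eudesm-4(15)-ene
Product: 21 junenol [(1S,2S,4aR,8aS)-4a-methyl-8-methylidene-2-(propan-2-yl)decahydronaphthalen-1-ol]
Conditions: Bu4NF, THF, 50 °C
Reagents that add atoms: none
Why: Fluoride-mediated desilylation frees the 6α-alcohol without acid, so the exocyclic alkene does not migrate.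

Step 15
Reactants: 21 junenol; 22 (E)-4-acetoxycinnamic acid
Product: 23 junenyl (E)-4-acetoxycinnamate
Conditions: EDC·HCl, DMAP (cat.), CH2Cl2, rt
Reagents that add atoms: (E)-4-acetoxycinnamic acid (22), CC(=O)Oc1ccc(/C=C/C(=O)O)cc1
Why: Steglich esterification (carbodiimide activation, acyl transfer by DMAP) acylates the hindered secondary alcohol with retention at C6, the phenol being masked as its acetate and the E-alkene coming from the acid.

Step 16
Reactants: 23 junenyl (E)-4-acetoxycinnamate
Product: 24 junenyl (E)-4-hydroxycinnamate [(1S,2S,4aR,8aS)-4a-methyl-8-methylidene-2-(propan-2-yl)decahydronaphthalen-1-yl (2E)-3-(4-hydroxyphenyl)prop-2-enoate]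
Conditions: pyrrolidine (2 equiv), CH2Cl2, 0 °C
Reagents that add atoms: none
Why: Chemoselective aminolysis: the activated aryl acetate is cleaved by pyrrolidine much faster than the hindered alkyl cinnamate, which releases the phenol of the target.

**Compound list**

1 | (+)-dihydrocarvone, (2R,5R)-2-methyl-5-(prop-1-en-2-yl)cyclohexan-1-one | CC(=C)[C@@H]1CC[C@@H](C)C(=O)C1 | starting material
2 | (R)-1-phenylethylamine | C[C@@H](N)c1ccccc1 | starting material
3 | methyl vinyl ketone | C=CC(C)=O | starting material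
4 | N-[(1R)-1-phenylethyl]imine of 1 (C2 epimers equilibrating through the enamine) | CC(=C)[C@@H]1CCC(C)C(=N[C@H](C)c2ccccc2)C1 | intermediate
5 | N-[(1R)-1-phenylethyl]imine of 6 | CC(=C)[C@@H]1CC[C@@](C)(CCC(C)=O)C(=N[C@H](C)c2ccccc2)C1 | intermediate
6 | (2S,5R)-2-methyl-2-(3-oxobutyl)-5-(prop-1-en-2-yl)cyclohexan-1-one | CC(=C)[C@@H]1CC[C@@](C)(CCC(C)=O)C(=O)C1 | intermediate
7 | (4aS,7R)-4a-methyl-7-(prop-1-en-2-yl)-4,4a,5,6,7,8-hexahydronaphthalen-2(3H)-one | CC(=C)[C@@H]1CC[C@@]2(C)CCC(=O)C=C2C1 | intermediate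
8 | (4aS,7R)-4a-methyl-7-(propan-2-yl)-4,4a,5,6,7,8-hexahydronaphthalen-2(3H)-one | CC(C)[C@@H]1CC[C@@]2(C)CCC(=O)C=C2C1 | intermediate
9 | 3-acetoxy-15-nor-eudesma-3,5-diene | CC(C)[C@@H]1CC[C@@]2(C)CCC(OC(C)=O)=CC2=C1 | intermediate
10 | 15-nor-eudesm-5-en-3-one | CC(C)[C@@H]1CC[C@@]2(C)CCC(=O)CC2=C1 | intermediate
11 | 15-nor-eudesm-5-en-3β-ol | CC(C)[C@@H]1CC[C@@]2(C)CC[C@H](O)CC2=C1 | intermediate
12 | O-(15-nor-eudesm-5-en-3β-yl) S-methyl dithiocarbonate | CC(C)[C@@H]1CC[C@@]2(C)CC[C@H](OC(=S)SC)CC2=C1 | intermediate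
13 | 15-nor-eudesm-5-ene, (4aR,7S)-4a-methyl-7-(propan-2-yl)-1,2,3,4,4a,5,6,7-octahydronaphthalene | CC(C)[C@@H]1CC[C@@]2(C)CCCCC2=C1 | intermediate
14 | 5α,6α-epoxy-15-nor-eudesmane | CC(C)[C@@H]1CC[C@@]2(C)CCCC[C@@]23O[C@@H]13 | intermediate
15 | 15-nor-eudesm-4-en-6α-ol | CC(C)[C@@H]1CC[C@@]2(C)CCCC=C2[C@H]1O | intermediate
16 | 6α-(tert-butyldimethylsilyloxy)-15-nor-eudesm-4-ene | CC(C)[C@@H]1CC[C@@]2(C)CCCC=C2[C@H]1O[Si](C)(C)C(C)(C)C | intermediate
17 | 4α-boryl-6α-(tert-butyldimethylsilyloxy)-15-nor-5α-eudesmane (drawn as the monoalkylborane) | CC(C)[C@@H]1CC[C@@]2(C)CCC[C@@H](B)[C@@H]2[C@H]1O[Si](C)(C)C(C)(C)C | intermediate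
18 | 6α-(tert-butyldimethylsilyloxy)-15-nor-5α-eudesman-4α-ol | CC(C)[C@@H]1CC[C@@]2(C)CCC[C@@H](O)[C@@H]2[C@H]1O[Si](C)(C)C(C)(C)C | intermediate
19 | 6α-(tert-butyldimethylsilyloxy)-15-nor-5α-eudesman-4-one | CC(C)[C@@H]1CC[C@@]2(C)CCCC(=O)[C@@H]2[C@H]1O[Si](C)(C)C(C)(C)C | intermediate
20 | 6α-(tert-butyldimethylsilyloxy)-5α-eudesm-4(15)-ene | CC(C)[C@@H]1CC[C@@]2(C)CCCC(=C)[C@@H]2[C@H]1O[Si](C)(C)C(C)(C)C | intermediate
21 | junenol, (1S,2S,4aR,8aS)-4a-methyl-8-methylidene-2-(propan-2-yl)decahydronaphthalen-1-ol | CC(C)[C@@H]1CC[C@@]2(C)CCCC(=C)[C@@H]2[C@H]1O | intermediate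
22 | (E)-4-acetoxycinnamic acid | CC(=O)Oc1ccc(/C=C/C(=O)O)cc1 | starting material
23 | junenyl (E)-4-acetoxycinnamate | CC(C)[C@@H]1CC[C@@]2(C)CCCC(=C)[C@@H]2[C@H]1OC(=O)/C=C/c3ccc(OC(C)=O)cc3 | intermediate
24 | junenyl (E)-4-hydroxycinnamate, CNP0321375.1 (5S,6S,7S,10R in eudesmane numbering) | C=C1CCC[C@]2(C)CC[C@@H](C(C)C)[C@H](OC(=O)/C=C/c3ccc(O)cc3)[C@@H]12 | target

**Step count**

Total steps: 16. Longest linear sequence: 16 (1 → 24); 22 is purchased.

**Three steps most likely to fail**

Step 1 (the auxiliary has to override the intrinsic facial bias of a ring that already carries a stereocentre, and the addition is slow).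

Step 9 (regiochemistry of the epoxide opening, together with the moderate face selectivity of step 8 on which C6 depends). The fallback sets out from 13 and returns at 19. SeO2 (cat.)/t-BuOOH in CH2Cl2 hydroxylates the allylic CH2 on the more substituted end of the alkene to give the allylic alcohol 15-nor-eudesm-5-en-4β-ol F1, and NaH/BnBr gives the benzyl ether F2. BH3·THF adds from the α face (boron at C6, hydrogen at C5) to give the alkylborane F3, which NaOH/H2O2 oxidises to the 6α-alcohol F4, so that C5 and C6 are set together in one syn addition. TBSOTf/2,6-lutidine gives the silyl ether F5, H2 over Pd/C removes the benzyl group to give the 4β-alcohol F6, and Dess–Martin oxidation gives 19.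

Step 13 (methylenation of a hindered, enolisable β-silyloxy ketone; risk of enolisation, C5 epimerisation or β-elimination). The fallback sets out from 19 and returns at 21. Me3SiCH2Li with anhydrous CeCl3 (THF, −78 °C) adds to the ketone without enolising it to give the β-hydroxysilane F7 (C4 configuration immaterial). Aqueous HF in MeCN then effects the Peterson elimination to the exocyclic alkene and removes the TBS group in the same flask, giving 21 directly.

**Further compounds**

F1 | step 9 | 15-nor-eudesm-5-en-4β-ol | CC(C)[C@@H]1CC[C@@]2(C)CCC[C@H](O)C2=C1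
F2 | step 9 | 4β-benzyloxy-15-nor-eudesm-5-ene | CC(C)[C@@H]1CC[C@@]2(C)CCC[C@H](OCc3ccccc3)C2=C1
F3 | step 9 | 4β-benzyloxy-6α-boryl-15-nor-5α-eudesmane (drawn as the monoalkylborane) | CC(C)[C@@H]1CC[C@@]2(C)CCC[C@H](OCc3ccccc3)[C@@H]2[C@H]1B
F4 | step 9 | 4β-benzyloxy-15-nor-5α-eudesman-6α-ol | CC(C)[C@@H]1CC[C@@]2(C)CCC[C@H](OCc3ccccc3)[C@@H]2[C@H]1O
F5 | step 9 | 4β-benzyloxy-6α-(tert-butyldimethylsilyloxy)-15-nor-5α-eudesmane | CC(C)[C@@H]1CC[C@@]2(C)CCC[C@H](OCc3ccccc3)[C@@H]2[C@H]1O[Si](C)(C)C(C)(C)C
F6 | step 9 | 6α-(tert-butyldimethylsilyloxy)-15-nor-5α-eudesman-4β-ol | CC(C)[C@@H]1CC[C@@]2(C)CCC[C@H](O)[C@@H]2[C@H]1O[Si](C)(C)C(C)(C)C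
F7 | step 13 | 6α-(tert-butyldimethylsilyloxy)-4-[(trimethylsilyl)methyl]-15-nor-5α-eudesman-4-ol (C4 epimers) | CC(C)[C@@H]1CC[C@@]2(C)CCCC(O)(C[Si](C)(C)C)[C@@H]2[C@H]1O[Si](C)(C)C(C)(C)C
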